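Readings and results were computed for an exercise; noise was put on by code.

1. The pitfall is to carry a feed's possible effect on yield over to the share of target in target plus isomer of the product; the share obeys its own clock.

| flask | starting material | second substrate | partner | free catalyst | remark | time |
|---|---|---|---|---|---|---|
| maple | 0.20 M | 0.20 M | 0.18 M | 5 mM | run made earlier |  |
| birch | 0.13 M | 0.20 M | 0.18 M | 5 mM | run made earlier |  |
| larch | 0.30 M | 0.20 M | 0.18 M | 5 mM | run made earlier |  |
| ochre | 0.20 M | 0.200 M | 0.180 M (fed, over 5.0 h) | 5.0 mM | all else is in the flask from the start; the feed brings no volume worth counting | 25 h |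
| teal | 0.20 M | 0.200 M | 0.180 M | 5.0 mM | everything together at the start | 25 h |
| green | 0.20 M (fed, over 5.0 h) | 0.200 M | 0.180 M | 5.0 mM | all else is in the flask from the start; the feed brings no volume worth counting | 25 h |

- maple (time / h: target / %, isomer of the product / %, starting material / %): 4.00: 12, 12, 25; 8.00: 10, 18, 18; 12.0: 9, 19, 11; 15.0: 4, 15, 14; 20.0: 4, 20, 9; 25.0: 4, 18, 5
- birch (time / h: target / %, isomer of the product / %, starting material / %): 1.33: 21, 2, 54; 2.00: 20, 9, 46; 3.00: 12, 8, 37; 5.00: 12, 15, 28; 10.0: 10, 19, 22; 15.0: 2, 22, 12
- larch (time / h: target / %, isomer of the product / %, starting material / %): 1.00: 13, 0, 49; 3.00: 10, 7, 26; 5.00: 7, 8, 20; 8.00: 5, 15, 13; 12.0: 9, 14, 9; 15.0: 1, 13, 8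

(each reading ± 2 percentage points)

- the analysis behind the earlier runs scatters by 2 percentage points, standard deviation

* the flask with the highest share of target in target plus isomer of the product ("all alike" if they lie within 1.5 percentage points) (ochre / teal / green / all alike)
* share of target in target plus isomer of the product at the end, ochre
* share of target in target plus isomer of the product at the end, teal
* share of target in target plus isomer of the product at the end, green

2. Between 1.33 h and 5.00 h, the birch share falls at a reading of 0.196 h⁻¹. Between 1.00 h and 5.00 h, the larch share falls at 0.191 h⁻¹, about the same at a different charge of starting material. Each is reckoned as a fall towards zero, so a floor in the share makes it a low value.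

3. Two times matter. The relaxation time of the share is 5.10 h. The time left after a feed ends, when the three recipes no longer differ in what goes in, is 20.0 h, which is longer.

4. Their ratio, the relaxation number N, is the share's fall rate over the rate of one remaining period: 3.92. Time drops out.

5. My own reckoning: the gap to the floor shrinks to 1.98% of its size, so ochre, teal and green should end alike. The late readings, scattering by 2 percentage points, place that floor poorly.

6. The forecast says all alike, with 13%, 13% and 14% for ochre, teal and green, since “all flasks approach the same ratio”.

7. The flasks give all alike: 25.0%, 25.0% and 25.0%.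

    2 starting material → self-condensation product (k = 1.30 M⁻¹ h⁻¹)
    partner + catalyst intermediate A → free catalyst + target (k = 210 M⁻¹ h⁻¹)
    partner + catalyst intermediate B → free catalyst + second product (k = 990 M⁻¹ h⁻¹)
    second substrate + free catalyst ⇌ catalyst intermediate B (K = 11.0 M⁻¹, k = 200 M⁻¹ h⁻¹)
    target + free catalyst ⇌ isomer of the product + free catalyst, rate k5*[free catalyst]*[target] forward; the back reaction follows from the equilibrium constant (K = 3.00, k = 87.0 M⁻¹ h⁻¹)
    starting material + free catalyst ⇌ catalyst intermediate A (K = 3.80 M⁻¹, k = 2900 M⁻¹ h⁻¹)

The forecast's choice holds, but its level lies low. The common value equals the equilibrium share 25.0%, which is thermodynamic control, and N for teal, with no feed, is 4.90. The main reason teal reaches that share is the backward run from catalyst intermediate A to starting material + free catalyst: the same flask without that run ends at 90.8%. Scaled in proportion to the charge of free catalyst, N for a neighbour of teal charged with 0.0013 M is 1.28, and that flask stays above the equilibrium share, ending at 33.9%.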